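**Retrosynthetic overview**
1. Last step: the ten-membered ring is closed at C6–C7 by an intramolecular chromium Barbier (Nozaki–Hiyama–Kishi-type) allylation of an acyclic epoxy aldehyde by its own 3-(bromomethyl)butenolide; this sets C6 and C7 and unveils the α-methylene lactone. The lactone-first, ring-closing-metathesis-at-C1=C10 route is deliberately not used.
2. Cyclisation precursor ⇐ Sharpless epoxidation (C4, C5), chemoselective allylic bromination and oxidation of an acyclic diol.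
3. Acyclic diol ⇐ vinylogous Mukaiyama aldol (C8–C9 bond; sets C8 and C9) between a geraniol-derived C9 enal and a 2-silyloxyfuran, then acylation of C9–OH.
4. Enal ⇐ geraniol (silylation, SeO2, MnO2); silyloxyfuran ⇐ 3-bromofuran-2(5H)-one (Stille hydroxymethylation, silylation).
5. Ring order: butenolide (bought as the furanone) → oxirane → ten-membered carbocycle last.

Positions C1–C15 follow the germacrane skeleton of the target; TBS = tert-butyldimethylsilyl, TMS = trimethylsilyl.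
Assumption: 3-bromofuran-2(5H)-one and (tributylstannyl)methanol are bought, and the chiral ammonium phenoxide of step 6 is the pseudoenantiomer found in a first screen to induce the sense shown.

**Step 1**
Reactants: 1 geraniol [(2E)-3,7-dimethylocta-2,6-dien-1-ol]
Product: 2 tert-butyl{[(2E)-3,7-dimethylocta-2,6-dien-1-yl]oxy}dimethylsilane
Conditions: TBSCl, imidazole, DMF, 0 °C to rt
Reagents that add atoms: tert-butyldimethylsilyl chloride CC(C)(C)[Si](C)(C)Cl
Why: Imidazole-promoted silylation of the primary allylic alcohol (the future C6–OH) gives an ether that survives the oxidations and the aldol; no stereocentre is formed.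

**Step 2**
Reactants: 2 tert-butyl{[(2E)-3,7-dimethylocta-2,6-dien-1-yl]oxy}dimethylsilane
Product: 3 (2E,6E)-8-[(tert-butyldimethylsilyl)oxy]-2,6-dimethylocta-2,6-dien-1-ol
Conditions: SeO2 (0.3 equiv), t-BuOOH (3 equiv), salicylic acid (0.1 equiv), CH2Cl2, 0 °C to rt
Reagents that add atoms: tert-butyl hydroperoxide CC(C)(C)OO
Why: Sharpless–Umbreit allylic oxidation (ene reaction then [2,3]-shift) attacks the E-methyl of the terminal trisubstituted olefin only and keeps the E geometry, giving the future C9 carbinol carbon.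

**Step 3**
Reactants: 3 (2E,6E)-8-[(tert-butyldimethylsilyl)oxy]-2,6-dimethylocta-2,6-dien-1-ol
Product: 4 (2E,6E)-8-[(tert-butyldimethylsilyl)oxy]-2,6-dimethylocta-2,6-dienal
Conditions: MnO2 (15 equiv), CH2Cl2, rt
Reagents that add atoms: none
Why: MnO2 oxidation of an allylic alcohol stops at the (E)-enal and leaves the silyl ether and both olefins untouched.

**Step 4**
Reactants: 5 3-bromofuran-2(5H)-one; 6 (tributylstannyl)methanol
Product: 7 3-(hydroxymethyl)furan-2(5H)-one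
Conditions: Pd(PPh3)4 (5 mol %), 1,4-dioxane, 90 °C
Reagents that add atoms: none
Why: Stille cross-coupling at the activated α-bromo enoate C–Br bond (zerovalent palladium) transfers the hydroxymethyl group in preference to butyl under neutral conditions that the base-sensitive butenolide tolerates.

**Step 5**
Reactants: 7 3-(hydroxymethyl)furan-2(5H)-one
Product: 9 tert-butyldimethyl{[2-(trimethylsilyloxy)furan-3-yl]methoxy}silane, via 3-{[(tert-butyldimethylsilyl)oxy]methyl}furan-2(5H)-one 8 (not isolated)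
Conditions: TBSCl, imidazole, CH2Cl2, 0 °C; then Et3N, TMSOTf, 0 °C (one pot, non-aqueous work-up)
Reagents that add atoms: tert-butyldimethylsilyl chloride CC(C)(C)[Si](C)(C)Cl; trimethylsilyl trifluoromethanesulfonate C[Si](C)(C)OS(=O)(=O)C(F)(F)F
Why: O-silylation of the primary alcohol followed by soft enolisation (removal of the acidic γ-proton and O-silylation) gives the aromatic 2-silyloxyfuran needed as vinylogous aldol donor.

**Step 6**
Reactants: 4 (2E,6E)-8-[(tert-butyldimethylsilyl)oxy]-2,6-dimethylocta-2,6-dienal; 9 tert-butyldimethyl{[2-(trimethylsilyloxy)furan-3-yl]methoxy}silane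
Product: 11 (5R)-3-{[(tert-butyldimethylsilyl)oxy]methyl}-5-[(1S,2E,6E)-8-[(tert-butyldimethylsilyl)oxy]-1-hydroxy-2,6-dimethylocta-2,6-dien-1-yl]furan-2(5H)-one, via trimethylsilyl ether of the aldol adduct 10 (not isolated)
Conditions: cinchonine- or cinchonidine-derived N-benzyl quaternary ammonium phenoxide (10 mol %, the one giving 8R,9S), THF–CH2Cl2, −78 °C; then 1 M aq. HCl, THF, 0 °C, 10 min
Reagents that add atoms: none
Why: Vinylogous Mukaiyama aldol under Lewis-base (phenoxide) activation: the chiral ammonium 2-furanolate ion pair adds through C5 to the aldehyde with no Lewis acid on the carbonyl, so the open transition state with opposed C–O dipoles gives the erythro adduct (as in fluoride-promoted additions of 2-silyloxyfurans) and the cation shields one face, setting C8 (R) and C9 (S).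

**Step 7**
Reactants: 11 (5R)-3-{[(tert-butyldimethylsilyl)oxy]methyl}-5-[(1S,2E,6E)-8-[(tert-butyldimethylsilyl)oxy]-1-hydroxy-2,6-dimethylocta-2,6-dien-1-yl]furan-2(5H)-one
Product: 12 (1S,2E,6E)-8-[(tert-butyldimethylsilyl)oxy]-1-[(2R)-4-{[(tert-butyldimethylsilyl)oxy]methyl}-5-oxo-2,5-dihydrofuran-2-yl]-2,6-dimethylocta-2,6-dien-1-yl 2-methylpropanoate
Conditions: isobutyryl chloride, pyridine, CH2Cl2, 0 °C
Reagents that add atoms: isobutyryl chloride CC(C)C(=O)Cl
Why: Acylation of the only free hydroxyl (C9) installs the isobutyrate with retention, under base weak and cold enough to avoid E1cB loss of the new ester from the butenolide.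

**Step 8**
Reactants: 12 (1S,2E,6E)-8-[(tert-butyldimethylsilyl)oxy]-1-[(2R)-4-{[(tert-butyldimethylsilyl)oxy]methyl}-5-oxo-2,5-dihydrofuran-2-yl]-2,6-dimethylocta-2,6-dien-1-yl 2-methylpropanoate
Product: 13 (1S,2E,6E)-8-hydroxy-1-[(2R)-4-(hydroxymethyl)-5-oxo-2,5-dihydrofuran-2-yl]-2,6-dimethylocta-2,6-dien-1-yl 2-methylpropanoate
Conditions: 48% aq. HF, MeCN, 0 °C
Reagents that add atoms: none
Why: Acidic fluoride desilylation removes both primary silyl ethers while the isobutyrate, the butenolide and the C8/C9 stereocentres are stable to acid.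

**Step 9**
Reactants: 13 (1S,2E,6E)-8-hydroxy-1-[(2R)-4-(hydroxymethyl)-5-oxo-2,5-dihydrofuran-2-yl]-2,6-dimethylocta-2,6-dien-1-yl 2-methylpropanoate
Product: 14 (1S,2E)-5-[(2S,3S)-3-(hydroxymethyl)-2-methyloxiran-2-yl]-1-[(2R)-4-(hydroxymethyl)-5-oxo-2,5-dihydrofuran-2-yl]-2-methylpent-2-en-1-yl 2-methylpropanoate
Conditions: Ti(OiPr)4 (20 mol %), diethyl L-(+)-tartrate (24 mol %), t-BuOOH (2 equiv), 4 Å molecular sieves, CH2Cl2, −20 °C
Reagents that add atoms: tert-butyl hydroperoxide CC(C)(C)OO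
Why: Sharpless asymmetric epoxidation acts only on C4=C5 (the butenolide olefin is electron-poor and C1=C10 has no free allylic hydroxyl), and L-(+)-tartrate gives the (4S,5S)-epoxide by the same facial rule that turns geraniol into (2S,3S)-epoxygeraniol.

**Step 10**
Reactants: 14 (1S,2E)-5-[(2S,3S)-3-(hydroxymethyl)-2-methyloxiran-2-yl]-1-[(2R)-4-(hydroxymethyl)-5-oxo-2,5-dihydrofuran-2-yl]-2-methylpent-2-en-1-yl 2-methylpropanoate
Product: 15 (1S,2E)-1-[(2R)-4-(bromomethyl)-5-oxo-2,5-dihydrofuran-2-yl]-5-[(2S,3S)-3-(hydroxymethyl)-2-methyloxiran-2-yl]-2-methylpent-2-en-1-yl 2-methylpropanoate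
Conditions: NBS (1.2 equiv), Me2S (1.5 equiv), CH2Cl2, −30 to 0 °C
Reagents that add atoms: N-bromosuccinimide O=C1CCC(=O)N1Br
Why: Corey–Kim bromination: the alkoxysulfonium of the allylic 2-(hydroxymethyl)enoate hydroxyl (C13) is displaced by bromide at low temperature, whereas that of the non-allylic epoxy alcohol (C6) is not and reverts on work-up.

**Step 11**
Reactants: 15 (1S,2E)-1-[(2R)-4-(bromomethyl)-5-oxo-2,5-dihydrofuran-2-yl]-5-[(2S,3S)-3-(hydroxymethyl)-2-methyloxiran-2-yl]-2-methylpent-2-en-1-yl 2-methylpropanoate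
Product: 16 (1S,2E)-1-[(2R)-4-(bromomethyl)-5-oxo-2,5-dihydrofuran-2-yl]-5-[(2S,3R)-3-formyl-2-methyloxiran-2-yl]-2-methylpent-2-en-1-yl 2-methylpropanoate
Conditions: TEMPO (10 mol %), PhI(OAc)2 (1.2 equiv), CH2Cl2, rt
Reagents that add atoms: none
Why: Oxoammonium (TEMPO) oxidation of the primary epoxy alcohol stops at the aldehyde under neutral conditions that spare the allylic bromide, the epoxide and the epimerisable C5 centre (its descriptor changes to R only through the priority of CHO).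

**Step 12**
Reactants: 16 (1S,2E)-1-[(2R)-4-(bromomethyl)-5-oxo-2,5-dihydrofuran-2-yl]-5-[(2S,3R)-3-formyl-2-methyloxiran-2-yl]-2-methylpent-2-en-1-yl 2-methylpropanoate
Product: 19 (1(10)E,4S,5S,6S,7S,8R,9S)-4,5-epoxy-6-hydroxy-9-(2-methylpropanoyloxy)germacra-1(10),11(13)-dien-12,8-olide, via allylchromium dichloride 17 (not isolated), via chromium alkoxide of the macrocycle 18 (not isolated)
Conditions: CrCl2 (10 equiv), THF, 25 °C, 0.002 M (16 added over 12 h); then H2O
Reagents that add atoms: none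
Why: Intramolecular Nozaki–Hiyama–Kishi-type chromium Barbier allylation: divalent chromium turns the allylic bromide into an allylchromium that adds through its γ-carbon (C7) to the aldehyde in a chair transition state, on the butenolide face opposite the C9 side chain (trans lactone, 7S), with the ring-locked E allyl terminus giving the anti C6/C7 relationship (6S), which is also the Felkin–Anh product anti to the epoxide C–O bond, so the three preferences converge on the target as the ten-membered ring closes.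

**Compound list**
1 | geraniol, (2E)-3,7-dimethylocta-2,6-dien-1-ol | OC/C=C(\C)CCC=C(C)C | starting material
2 | tert-butyl{[(2E)-3,7-dimethylocta-2,6-dien-1-yl]oxy}dimethylsilane | CC(C)(C)[Si](C)(C)OC/C=C(\C)CCC=C(C)C | intermediate
3 | (2E,6E)-8-[(tert-butyldimethylsilyl)oxy]-2,6-dimethylocta-2,6-dien-1-ol | CC(C)(C)[Si](C)(C)OC/C=C(\C)CC/C=C(\C)CO | intermediate
4 | (2E,6E)-8-[(tert-butyldimethylsilyl)oxy]-2,6-dimethylocta-2,6-dienal | CC(C)(C)[Si](C)(C)OC/C=C(\C)CC/C=C(\C)C=O | intermediate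
5 | 3-bromofuran-2(5H)-one | O=C1OCC=C1Br | starting material
6 | (tributylstannyl)methanol | CCCC[Sn](CCCC)(CCCC)CO | starting material
7 | 3-(hydroxymethyl)furan-2(5H)-one | O=C1OCC=C1CO | intermediate
8 | 3-{[(tert-butyldimethylsilyl)oxy]methyl}furan-2(5H)-one | O=C1OCC=C1CO[Si](C)(C)C(C)(C)C | intermediate
9 | tert-butyldimethyl{[2-(trimethylsilyloxy)furan-3-yl]methoxy}silane | C[Si](C)(C)Oc1occc1CO[Si](C)(C)C(C)(C)C | intermediate
10 | (5R)-3-{[(tert-butyldimethylsilyl)oxy]methyl}-5-[(1S,2E,6E)-8-[(tert-butyldimethylsilyl)oxy]-2,6-dimethyl-1-(trimethylsilyloxy)octa-2,6-dien-1-yl]furan-2(5H)-one | CC(C)(C)[Si](C)(C)OC/C=C(\C)CC/C=C(\C)[C@H](O[Si](C)(C)C)[C@@H]1OC(=O)C(CO[Si](C)(C)C(C)(C)C)=C1 | intermediate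
11 | (5R)-3-{[(tert-butyldimethylsilyl)oxy]methyl}-5-[(1S,2E,6E)-8-[(tert-butyldimethylsilyl)oxy]-1-hydroxy-2,6-dimethylocta-2,6-dien-1-yl]furan-2(5H)-one | CC(C)(C)[Si](C)(C)OC/C=C(\C)CC/C=C(\C)[C@H](O)[C@@H]1OC(=O)C(CO[Si](C)(C)C(C)(C)C)=C1 | intermediate
12 | (1S,2E,6E)-8-[(tert-butyldimethylsilyl)oxy]-1-[(2R)-4-{[(tert-butyldimethylsilyl)oxy]methyl}-5-oxo-2,5-dihydrofuran-2-yl]-2,6-dimethylocta-2,6-dien-1-yl 2-methylpropanoate | CC(C)(C)[Si](C)(C)OC/C=C(\C)CC/C=C(\C)[C@H](OC(=O)C(C)C)[C@@H]1OC(=O)C(CO[Si](C)(C)C(C)(C)C)=C1 | intermediate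
13 | (1S,2E,6E)-8-hydroxy-1-[(2R)-4-(hydroxymethyl)-5-oxo-2,5-dihydrofuran-2-yl]-2,6-dimethylocta-2,6-dien-1-yl 2-methylpropanoate | OC/C=C(\C)CC/C=C(\C)[C@H](OC(=O)C(C)C)[C@@H]1OC(=O)C(CO)=C1 | intermediate
14 | (1S,2E)-5-[(2S,3S)-3-(hydroxymethyl)-2-methyloxiran-2-yl]-1-[(2R)-4-(hydroxymethyl)-5-oxo-2,5-dihydrofuran-2-yl]-2-methylpent-2-en-1-yl 2-methylpropanoate | OC[C@@H]1O[C@@]1(C)CC/C=C(\C)[C@H](OC(=O)C(C)C)[C@@H]1OC(=O)C(CO)=C1 | intermediate
15 | (1S,2E)-1-[(2R)-4-(bromomethyl)-5-oxo-2,5-dihydrofuran-2-yl]-5-[(2S,3S)-3-(hydroxymethyl)-2-methyloxiran-2-yl]-2-methylpent-2-en-1-yl 2-methylpropanoate | OC[C@@H]1O[C@@]1(C)CC/C=C(\C)[C@H](OC(=O)C(C)C)[C@@H]1OC(=O)C(CBr)=C1 | intermediate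
16 | (1S,2E)-1-[(2R)-4-(bromomethyl)-5-oxo-2,5-dihydrofuran-2-yl]-5-[(2S,3R)-3-formyl-2-methyloxiran-2-yl]-2-methylpent-2-en-1-yl 2-methylpropanoate | O=C[C@@H]1O[C@@]1(C)CC/C=C(\C)[C@H](OC(=O)C(C)C)[C@@H]1OC(=O)C(CBr)=C1 | intermediate
17 | allylchromium dichloride of 16 (CrCl2 in place of Br on the butenolide CH2) | O=C[C@@H]1O[C@@]1(C)CC/C=C(\C)[C@H](OC(=O)C(C)C)[C@@H]1OC(=O)C(C[Cr](Cl)Cl)=C1 | intermediate
18 | dichlorochromium alkoxide of 19 at O6 | C=C1C(=O)O[C@@H]2[C@@H]1[C@H](O[Cr](Cl)Cl)[C@@H]1O[C@@]1(C)CC/C=C(\C)[C@@H]2OC(=O)C(C)C | intermediate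
19 | (1(10)E,4S,5S,6S,7S,8R,9S)-4,5-epoxy-6-hydroxy-9-(2-methylpropanoyloxy)germacra-1(10),11(13)-dien-12,8-olide (CNP0220196.1) | C=C1C(=O)O[C@@H]2[C@@H]1[C@H](O)[C@@H]1O[C@@]1(C)CC/C=C(\C)[C@@H]2OC(=O)C(C)C | target

**Total step count:** 12. **Longest linear sequence:** 10 steps (1 to 19 through steps 1, 2, 3, 6, 7, 8, 9, 10, 11, 12).

**The three steps most likely to fail**

First, step 12, the macrocyclisation. The α,β-epoxy aldehyde may be reduced or opened by the chromium reagent, the ring may close with the wrong C6 configuration, or oligomers may dominate. The fallback sets out from 13 and comes back at 19. Diol 13 is oxidised with MnO2, which touches only the electron-rich C6 allylic alcohol, to give (1S,2E,6E)-1-[(2R)-4-(hydroxymethyl)-5-oxo-2,5-dihydrofuran-2-yl]-2,6-dimethyl-8-oxoocta-2,6-dien-1-yl 2-methylpropanoate F1. Corey–Kim bromination (NBS, Me2S) of its only hydroxyl gives (1S,2E,6E)-1-[(2R)-4-(bromomethyl)-5-oxo-2,5-dihydrofuran-2-yl]-2,6-dimethyl-8-oxoocta-2,6-dien-1-yl 2-methylpropanoate F2. CrCl2 in dilute THF closes the ring on the enal, the substrate class of the known costunolide-type closures, to give (1(10)E,4E)-6-hydroxy-9-(2-methylpropanoyloxy)germacra-1(10),4,11(13)-trien-12,8-olide with the C6 to C9 configuration of 19 F3. The epoxide is then set last under reagent control by Sharpless epoxidation of this secondary allylic alcohol (Ti(OiPr)4, diethyl L-(+)-tartrate, t-BuOOH); the 6R carbinol and L-(+)-tartrate are the matched pair that gives the erythro (4S,5S) epoxide 19.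

Second, step 6, the aldol. The erythro/threo ratio or the enantioselectivity of the ion-pair vinylogous aldol may be inadequate for this enal and this 3-substituted furan. The fallback sets out from 4 and comes back at 12, building C8/C9 by reagent-controlled allylboration and the butenolide by ring-closing metathesis.
- Enal 4 is treated with (Z)-γ-(methoxymethoxy)allyldiisopinocampheylborane (from allyl methoxymethyl ether, s-BuLi, B-methoxydiisopinocampheylborane of the required antipode and BF3·OEt2), with oxidative work-up. This gives the syn adduct (3R,4R,5E,9E)-11-[(tert-butyldimethylsilyl)oxy]-3-(methoxymethoxy)-5,9-dimethylundeca-1,5,9-trien-4-ol F4.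
- Mitsunobu esterification with isobutyric acid (PPh3, DIAD) inverts C9, which has no acidic neighbour at this stage, to give (3R,4S,5E,9E)-11-[(tert-butyldimethylsilyl)oxy]-3-(methoxymethoxy)-5,9-dimethylundeca-1,5,9-trien-4-yl 2-methylpropanoate F5.
- ZnBr2 and n-PrSH remove the methoxymethyl group to give (3R,4S,5E,9E)-11-[(tert-butyldimethylsilyl)oxy]-3-hydroxy-5,9-dimethylundeca-1,5,9-trien-4-yl 2-methylpropanoate F6.
- Separately, commercial ethyl 2-(hydroxymethyl)acrylate is silylated (TBSCl, imidazole) to ethyl 2-{[(tert-butyldimethylsilyl)oxy]methyl}prop-2-enoate F7 and saponified (LiOH) to 2-{[(tert-butyldimethylsilyl)oxy]methyl}prop-2-enoic acid F8.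
- DCC/DMAP coupling of this acid with the alcohol gives (3R,4S,5E,9E)-11-[(tert-butyldimethylsilyl)oxy]-5,9-dimethyl-4-(2-methylpropanoyloxy)undeca-1,5,9-trien-3-yl 2-{[(tert-butyldimethylsilyl)oxy]methyl}prop-2-enoate F9.
- Ring-closing metathesis with the second-generation Hoveyda–Grubbs catalyst (toluene, 80 °C) closes the butenolide to 12.

Third, step 10, the chemoselective bromination. The Corey–Kim reagent may fail to discriminate cleanly between the allylic hydroxyl and the epoxy alcohol, or may damage the epoxide. The fallback sets out from 7 and comes back at 15, installing the bromide while C6–OH is still silylated.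
- Furanone 7 is bis-silylated (TMSOTf, Et3N) to trimethyl{[2-(trimethylsilyloxy)furan-3-yl]methoxy}silane F10.
- The ammonium phenoxide aldol with 4 as in step 6, then dilute HCl (both trimethylsilyl groups off), gives (5R)-5-[(1S,2E,6E)-8-[(tert-butyldimethylsilyl)oxy]-1-hydroxy-2,6-dimethylocta-2,6-dien-1-yl]-3-(hydroxymethyl)furan-2(5H)-one F11.
- Appel bromination (CBr4, PPh3, −30 °C) of the primary allylic hydroxyl, much faster than the hindered secondary one, gives (5R)-3-(bromomethyl)-5-[(1S,2E,6E)-8-[(tert-butyldimethylsilyl)oxy]-1-hydroxy-2,6-dimethylocta-2,6-dien-1-yl]furan-2(5H)-one F12.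
- Isobutyryl chloride and 2,6-lutidine give (1S,2E,6E)-1-[(2R)-4-(bromomethyl)-5-oxo-2,5-dihydrofuran-2-yl]-8-[(tert-butyldimethylsilyl)oxy]-2,6-dimethylocta-2,6-dien-1-yl 2-methylpropanoate F13.
- Aqueous HF in MeCN gives (1S,2E,6E)-1-[(2R)-4-(bromomethyl)-5-oxo-2,5-dihydrofuran-2-yl]-8-hydroxy-2,6-dimethylocta-2,6-dien-1-yl 2-methylpropanoate F14.
- Sharpless epoxidation exactly as in step 9 gives 15.

**Further compounds**
F1 | step 12 | (1S,2E,6E)-1-[(2R)-4-(hydroxymethyl)-5-oxo-2,5-dihydrofuran-2-yl]-2,6-dimethyl-8-oxoocta-2,6-dien-1-yl 2-methylpropanoate | O=C/C=C(\C)CC/C=C(\C)[C@H](OC(=O)C(C)C)[C@@H]1OC(=O)C(CO)=C1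
F2 | step 12 | (1S,2E,6E)-1-[(2R)-4-(bromomethyl)-5-oxo-2,5-dihydrofuran-2-yl]-2,6-dimethyl-8-oxoocta-2,6-dien-1-yl 2-methylpropanoate | O=C/C=C(\C)CC/C=C(\C)[C@H](OC(=O)C(C)C)[C@@H]1OC(=O)C(CBr)=C1
F3 | step 12 | (1(10)E,4E)-6-hydroxy-9-(2-methylpropanoyloxy)germacra-1(10),4,11(13)-trien-12,8-olide with the C6 to C9 configuration of 19 | C=C1C(=O)O[C@@H]2[C@@H]1[C@H](O)/C=C(\C)CC/C=C(\C)[C@@H]2OC(=O)C(C)C
F4 | step 6 | (3R,4R,5E,9E)-11-[(tert-butyldimethylsilyl)oxy]-3-(methoxymethoxy)-5,9-dimethylundeca-1,5,9-trien-4-ol | CC(C)(C)[Si](C)(C)OC/C=C(\C)CC/C=C(\C)[C@@H](O)[C@H](OCOC)C=C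
F5 | step 6 | (3R,4S,5E,9E)-11-[(tert-butyldimethylsilyl)oxy]-3-(methoxymethoxy)-5,9-dimethylundeca-1,5,9-trien-4-yl 2-methylpropanoate | CC(C)(C)[Si](C)(C)OC/C=C(\C)CC/C=C(\C)[C@H](OC(=O)C(C)C)[C@H](OCOC)C=C
F6 | step 6 | (3R,4S,5E,9E)-11-[(tert-butyldimethylsilyl)oxy]-3-hydroxy-5,9-dimethylundeca-1,5,9-trien-4-yl 2-methylpropanoate | CC(C)(C)[Si](C)(C)OC/C=C(\C)CC/C=C(\C)[C@H](OC(=O)C(C)C)[C@H](O)C=C
F7 | step 6 | ethyl 2-{[(tert-butyldimethylsilyl)oxy]methyl}prop-2-enoate | CCOC(=O)C(=C)CO[Si](C)(C)C(C)(C)C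
F8 | step 6 | 2-{[(tert-butyldimethylsilyl)oxy]methyl}prop-2-enoic acid | OC(=O)C(=C)CO[Si](C)(C)C(C)(C)C
F9 | step 6 | (3R,4S,5E,9E)-11-[(tert-butyldimethylsilyl)oxy]-5,9-dimethyl-4-(2-methylpropanoyloxy)undeca-1,5,9-trien-3-yl 2-{[(tert-butyldimethylsilyl)oxy]methyl}prop-2-enoate | CC(C)(C)[Si](C)(C)OC/C=C(\C)CC/C=C(\C)[C@H](OC(=O)C(C)C)[C@H](OC(=O)C(=C)CO[Si](C)(C)C(C)(C)C)C=C
F10 | step 10 | trimethyl{[2-(trimethylsilyloxy)furan-3-yl]methoxy}silane | C[Si](C)(C)OCc1ccoc1O[Si](C)(C)C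
F11 | step 10 | (5R)-5-[(1S,2E,6E)-8-[(tert-butyldimethylsilyl)oxy]-1-hydroxy-2,6-dimethylocta-2,6-dien-1-yl]-3-(hydroxymethyl)furan-2(5H)-one | CC(C)(C)[Si](C)(C)OC/C=C(\C)CC/C=C(\C)[C@H](O)[C@@H]1OC(=O)C(CO)=C1
F12 | step 10 | (5R)-3-(bromomethyl)-5-[(1S,2E,6E)-8-[(tert-butyldimethylsilyl)oxy]-1-hydroxy-2,6-dimethylocta-2,6-dien-1-yl]furan-2(5H)-one | CC(C)(C)[Si](C)(C)OC/C=C(\C)CC/C=C(\C)[C@H](O)[C@@H]1OC(=O)C(CBr)=C1
F13 | step 10 | (1S,2E,6E)-1-[(2R)-4-(bromomethyl)-5-oxo-2,5-dihydrofuran-2-yl]-8-[(tert-butyldimethylsilyl)oxy]-2,6-dimethylocta-2,6-dien-1-yl 2-methylpropanoate | CC(C)(C)[Si](C)(C)OC/C=C(\C)CC/C=C(\C)[C@H](OC(=O)C(C)C)[C@@H]1OC(=O)C(CBr)=C1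
F14 | step 10 | (1S,2E,6E)-1-[(2R)-4-(bromomethyl)-5-oxo-2,5-dihydrofuran-2-yl]-8-hydroxy-2,6-dimethylocta-2,6-dien-1-yl 2-methylpropanoate | OC/C=C(\C)CC/C=C(\C)[C@H](OC(=O)C(C)C)[C@@H]1OC(=O)C(CBr)=C1
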